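The decision for this flask is what the first end groups missing from the over-reaction product are: free ends held in a balance, or material lost to something the columns do not show.

| setting | south-east | south-west | flask |
|---|---|---|---|
| first end groups | 1 M | 0.67 M | 1.0 M |
| second end groups | 1.05 equiv (in portions, 2) | 1.05 equiv (in portions, 2) | 1.05 equiv (in portions, 2) |
| remark | the very flask that is asked about, followed so far; portions every 8.0 s | run made earlier; portions every 8.0 s | the portions of second end groups follow each other after 8.0 s, the first at the start |
| time |  |  | 5.0 min |

south-east run (percent of the first end groups charged)

| time / s | over-reaction product / % | links / % |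
|---|---|---|
| 20.0 | 73.2 | 2.8 |
| 40.0 | 78.6 | 0 |
| 50.0 | 79.5 | 1.4 |
| 80.0 | 78.8 | 0.3 |
| 90.0 | 79.3 | 1.5 |

south-west run (percent of the first end groups charged)

| time / min | over-reaction product / % | links / % |
|---|---|---|
| 0.250 | 71.2 | 7.7 |
| 0.500 | 83.0 | 0 |
| 1.00 | 85.8 | 0 |
| 2.00 | 85.2 | 0 |
| 4.00 | 83.5 | 0.8 |

(standard deviation of a reading: 1 percentage point)

1. which holds at 5.0 min: what has brought the reaction to rest, or that it has not come to rest (it is still moving / all of the first end groups has reacted / the second end groups has run out first / forward and back rates have come level)
2. how much over-reaction product there is at 5.0 min, in percent of the first end groups charged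

- the reaction counts as stopped when no species that holds the first end groups changes by six tenths of a point or more over the second half of the time

Read down the south-east table first. Over-reaction product is flat from 40.0 s, while links read no higher than 1.5%, and the flask has 5.0 min, 7.50 times as long, so the end state is what matters. From 40.0 s on, the product averages 79.0%, a gap of 21.0%. Now read across to the south-west table, where the rows from 1.00 min average 84.8%, a gap of 15.2%.

The dilute run has the smaller gap, and a plain balance of two end groups with one product shifts back on dilution, so this reckoning reads the gap as a loss. Dividing each gap by c(first end groups) gives the loss per molar, g: 0.210 M⁻¹ and 0.226 M⁻¹, alike within readings good to 1 percentage point. Their mean is 0.218 M⁻¹. The reckoning commits to first end groups reacting away, with 78.2% over-reaction product at 1.0 M.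

The forecast gives 78.8%, but as its end forward and back rates have come level, since the shift “points to a concentration-dependent balance”.

The flask gives: all of the first end groups has reacted, with 79.7% over-reaction product.

    links → over-reaction product (k = 0.260 s⁻¹)
    first end groups + second end groups ⇌ links + by-product (K = 8.70, k = 3.61 M⁻¹ s⁻¹)
    links + by-product → side product (k = 0.112 M⁻¹ s⁻¹)

At 5.00 min first end groups stand at 0%, and side product at 20.3%, or 0.203 M⁻¹ against g of 0.218 M⁻¹. In the flask at 0.0561 min, links go to over-reaction product 5.1 times as fast as to side product, a ratio of that moment, and the second route takes by-product, which ends at 0.797 M in the flask.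

In the neighbour at 0.25 M, g gives a gap of 5.45%, so 94.5% over-reaction product. That flask gives 93.7%, with 6.35% side product.

The earlier runs and the new flask were generated by integration for substances that don't exist, noise included.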